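- Tuesday's: free monomer 0.030 M; initiator 0.13 mM; temperature 25 °C; the very flask that is asked about, followed so far
- flask: free monomer 0.030 M; initiator 0.13 mM; temperature 25 °C; time 20 min

- Tuesday's (time / min: monomer in chains / %): 1.33: 2.9; 2.50: 8.8; 5.00: 24.8; 8.00: 37.6; 15.0: 50.2

(each reading ± 0.5 percentage points)

- alder: at 20 min raise the temperature by 25 K, then wait 10 min
- ash: at 20 min add free monomer, 50.0% of the amount charged, then wait 10 min
- elm: at 20 min add initiator, 100% of the amount charged, then wait 10 min
- cedar: change nothing and wait 10 min more

- monomer in chains is meant together with its idle complex
- what is added takes up no volume worth counting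
- on the list of suspects stand: free monomer + initiator -> living end + monomer in chains; monomer in chains + initiator <-> isomer of the product + initiator; initiator + monomer in chains <-> idle complex; free monomer + living end -> monomer in chains + living end

1. monomer in chains, in percent of the free monomer first charged, at 20 min
2. the option that brings most further monomer in chains ("none" if no option brings more than 2 percentage points) (alder / ash / elm / cedar / none)
3. monomer in chains present, in percent of the free monomer first charged, after alder
4. monomer in chains present, in percent of the free monomer first charged, after cedar

Count the charged free monomer first. At 15.0 min Tuesday's flask holds 50.2% of it in chains, and the gain is dying: the last 7.00 min added 13 percentage points, whereas the 2.50 min up to 5.00 min added 16 points. So the curve is flattening near half of the charge.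

Read that as a balance of monomer in chains + initiator <-> isomer of the product + initiator. Divide the forward rate by the back rate: initiator stands on both sides and cancels, time drops out, and one number remains (thermodynamic control). Keep it as the split, monomer in chains divided by the rest of the charge, here 1.01. It is a reading with scatter, and any free monomer left still counts in that rest.

My reckoning holds the split. Expect "now" a little above the last reading, and expect no help from extra initiator. Fresh monomer in ash, at this split, I reckon to bring 25 points.

Now turn the question round. For alder to beat ash, by that reckoning, the share in chains has to pass 75.3%, a split of 3.05, which is a rise by a factor 3.02. These readings come from one temperature and show neither the size nor the sign of that shift, so I name ash and leave heat open. Watch the split after heating.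

The forecast gives 50% (46% to 54%) for "now", 47% (40% to 55%) after cedar and 41% (28% to 54%) after alder, and it names ash. On heat it says: “Heating speeds isomerisation towards equilibrium, so it loses product.” There it differs from me, since I leave the direction open.

The flask gives 51.1% at 20 min and 51.3% after cedar. Alder brings 34 points, more than ash with 27 points, elm with 0.15 points or cedar with 0.22 points, so the best is alder.

    free monomer + initiator → living end + monomer in chains (k = 0.0570 M⁻¹ s⁻¹, Ea = 62.0 kJ mol⁻¹)
    monomer in chains + initiator ⇌ isomer of the product + initiator, rate k2*[initiator]*[monomer in chains] forward; the back reaction follows from the equilibrium constant (K = 0.950, k = 70.0 M⁻¹ s⁻¹, Ea = 44.0 kJ mol⁻¹, ΔH = −55.0 kJ mol⁻¹)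
    initiator + monomer in chains ⇌ idle complex (K = 13.0 M⁻¹, k = 0.300 M⁻¹ s⁻¹, Ea = 58.0 kJ mol⁻¹, ΔH = −57.0 kJ mol⁻¹)
    free monomer + living end → monomer in chains + living end, rate k4*[living end]*[free monomer] (k = 57.0 M⁻¹ s⁻¹, Ea = 38.0 kJ mol⁻¹)
    (constants at 25 °C)

Left to 200 min, the flask holds free monomer at 0% and a split of 1.05. Alder's 85.4%, counted the same way, is a split of 5.85, past the 3.05 reckoned from the readings. The repeat at 50 °C stands at 20.0 min with free monomer at 0%, monomer in chains at 85.4% and isomer of the product at 14.6%, a split of 5.85.

(The readings were generated by integration for substances that don't exist, and the scatter is random.)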